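**A direct plan and its weak steps**

A direct plan would build the fully O-methylated heptamer from halogenated methoxyphenols by copper-mediated diaryl ether couplings and finish with BBr3.
The ring pairs B–C and D–E would both come from one bromophenol A1, made by adding the oxygen of a 2,6-dimethoxyphenol to a quinone monoketal of the ring C phenol.
A1 would be extended to a trimer phenol A2 and to a tetramer bromide A3; an Ullmann coupling of A2 with A3 would give the octadeca-O-methyl ether A4, and demethylation would free the eighteen phenols.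
First weak step, the ortho-aryloxylation that makes A1: a di-ortho-substituted phenol as oxygen nucleophile toward a quinone monoketal has no close precedent, and both halves of the plan depend on it.
Second weak step, the couplings in which A1 is at once a phenol and an aryl bromide: self-condensation would be held back only by excess partner, slow addition or iodide-versus-bromide discrimination.
Third weak step, the final Ullmann union of trimer and tetramer: its nucleophile is a phenol flanked by an aryloxy and a methoxy group, so it would need about 110 °C for days on the most valuable material.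

**Retrosynthetic overview of the new route**

1. Each of the six ether bonds joins a phenol oxygen to a ring carbon that lies ortho or para to another oxygen: C1 of ring A and C4 of rings B, D, F (between two C–O carbons), and C6 of rings C, E (between C–OAr and C–OH). Each bond is therefore cut on the side opposite to the direct plan: the oxygen stays on the right-hand ring as a phenol, and the left-hand ring becomes a quinone diazide, a rhodium-carbenoid precursor with the carbene at exactly that carbon.
2. Two monomers suffice: para-quinone diazide 5 (rings F, D, B, A) and ortho-quinone diazide 10 (rings E, C). The chain grows from ring G (phenol 6) in the order F, E, D, C, B, A. Each ring arrives as a cyclohexadienone and aromatises in the bond-forming step, and its carbonyl oxygen becomes the phenol that makes the next bond, a laboratory copy of the oxidative phenol coupling presumed for phlorotannins.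
3. There is no halogen, no copper and no protecting-group step. The oxygen-flanked carbon is always the electrophile (a carbene carbon, reached at 50 °C), the nucleophile is always a phenol with a free ortho position, and no monomer carries a nucleophile and a leaving group together. The one selectivity issue that remains is chain overgrowth in steps 7, 9 and 10, handled by an excess of the recoverable phenol.
4. BBr3 then frees all eighteen phenols.

Key step: step 6

Remark: the target has no stereocentre and its diaryl ether bonds are taken as freely rotating; the quinone diazides 5 and 10 are handled in solution and in the dark.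

**Route**

Step 1
Reactants: 1 1,3-dimethoxy-2-nitrobenzene
Product: 3 4-amino-3,5-dimethoxyphenol, via N-(2,6-dimethoxyphenyl)hydroxylamine 2 (not isolated)
Conditions: Zn, NH4Cl, THF/H2O, 0–10 °C; filter; 1.5 M H2SO4, 60 °C, Ar; NaHCO3 to pH 7
Reagents that add atoms: water, O
Why: Bamberger rearrangement: zinc reduces the nitro group to the N-arylhydroxylamine 2, acid removes water to give a nitrenium ion stabilised by the two ortho methoxy groups, and water adds at the only free conjugated position, para to nitrogen, so the amino group ends between the two methoxy groups with the new OH para to it.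

Step 2
Reactants: 3 4-amino-3,5-dimethoxyphenol
Product: 5 4-diazo-3,5-dimethoxycyclohexa-2,5-dien-1-one, via 4-hydroxy-2,6-dimethoxybenzenediazonium chloride 4 (not isolated)
Conditions: NaNO2, 2 M HCl, 0 °C; NaHCO3 to pH 7; CH2Cl2 extraction, dark
Reagents that add atoms: sodium nitrite, [Na+].[O-]N=O
Why: diazotisation of a para-aminophenol; the 4-hydroxybenzenediazonium ion loses its phenolic proton near neutrality and should give the neutral para-quinone diazide, a known compound class, which is extracted away from the salts.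

Step 3
Reactants: 6 3,4,5-trimethoxyphenol
Product: 7 sodium 4-[(E)-(2-hydroxy-4,5,6-trimethoxyphenyl)diazenyl]benzenesulfonate
Conditions: sulfanilic acid, Na2CO3, NaNO2, HCl, H2O, 0 °C; then 6, Na2CO3, H2O/MeOH, 0–5 °C; NaCl
Reagents that add atoms: sulfanilic acid, Nc1ccc(cc1)S(=O)(=O)O; sodium nitrite, [Na+].[O-]N=O; sodium carbonate, [Na+].[Na+].[O-]C([O-])=O
Why: azo coupling of a phenoxide with an arenediazonium ion; the para position of 6 carries OMe, so coupling can take place only at the two equivalent ortho positions and a single regioisomer with an E azo group should form.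

Step 4
Reactants: 7 sodium 4-[(E)-(2-hydroxy-4,5,6-trimethoxyphenyl)diazenyl]benzenesulfonate
Product: 10 6-diazo-3,4,5-trimethoxycyclohexa-2,4-dien-1-one, via 2-amino-3,4,5-trimethoxyphenol 8 (not isolated), via 2-hydroxy-4,5,6-trimethoxybenzenediazonium chloride 9 (not isolated)
Conditions: Na2S2O4, H2O/EtOH, 50 °C, Ar; EtOAc extraction; then NaNO2, 2 M HCl, 0 °C; NaHCO3 to pH 7; CH2Cl2 extraction, dark
Reagents that add atoms: sodium nitrite, [Na+].[O-]N=O
Why: reductive cleavage of the azo group by dithionite, the classical way to ortho-aminophenols (the sulfanilate stays in water), followed by diazotisation; deprotonation of the ortho-hydroxy diazonium ion should give the ortho-quinone diazide.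

Step 5
Reactants: 6 3,4,5-trimethoxyphenol; 5 4-diazo-3,5-dimethoxycyclohexa-2,5-dien-1-one
Product: 11 3,5-dimethoxy-4-(3,4,5-trimethoxyphenoxy)phenol (rings F-G)
Conditions: 6 (3 equiv), Rh2(OAc)4 (1 mol %), 4 Å MS, ClCH2CH2Cl, 50 °C, Ar, dark; 5 (1 equiv) added over 6 h
Reagents that add atoms: none
Why: Proposed new method: divalent rhodium should expel N2 from 5 to give a 4-oxocyclohexa-2,5-dienylidene carbenoid (a metal-bound aryl cation with a para phenoxide), the phenol oxygen of 6 adds to the carbenoid carbon, and loss of the metal with proton transfer to the former carbonyl oxygen gives the ether at C4 of ring F and the free phenol at C1; the closest known reaction types are the Rh2(OAc)4-catalysed O–H insertion of phenols into carbenoids from diazo esters and 2-diazo-1,3-diones and the O–H insertion of alcohols and C–H arylation of arenes with quinone diazide carbenoids; C-arylation is disfavoured because the carbenoid carbon lies between two methoxy-bearing carbons, and overgrowth is held back by the threefold excess of cheap 6.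

Step 6
Reactants: 11 3,5-dimethoxy-4-(3,4,5-trimethoxyphenoxy)phenol; 10 6-diazo-3,4,5-trimethoxycyclohexa-2,4-dien-1-one
Product: 12 2-[3,5-dimethoxy-4-(3,4,5-trimethoxyphenoxy)phenoxy]-3,4,5-trimethoxyphenol (rings E-F-G)
Conditions: 11 (1.3 equiv), Rh2(OAc)4 (2 mol %), 4 Å MS, ClCH2CH2Cl, 50 °C, Ar, dark; 10 (1 equiv) added over 6 h
Reagents that add atoms: none
Why: Proposed new method: divalent rhodium should take up the diazo carbon C6 of 10 and expel N2 to give a 6-oxocyclohexa-2,4-dienylidene carbenoid, a metal-bound aryl cation with an ortho phenoxide, to which the phenol oxygen of 11 adds; loss of the metal aromatises the ring and the proton passes from the oxonium to the carbonyl oxygen, so that the ether at C6 of ring E and the free phenol at C1 arise together. The closest known reaction types are the Rh2(OAc)4-catalysed O–H insertion of phenols into carbenoids from diazo esters and 2-diazo-1,3-diones and the O–H insertion of alcohols and C–H arylation of arenes with carbenoids from ortho- and para-quinone diazides. No ring is closed and no stereocentre is formed. The step needs O- over C-attack of the electron-rich phenol, secured by the carbenoid carbon lying between C=O and C–OMe, so that C-arylation would have to build a tri-ortho-substituted biaryl, and it needs carbenoid formation instead of Wolff ring contraction, which asks for light or much higher temperature. It also needs a single insertion: the phenol it unmasks sits ortho to the new aryloxy group and is less accessible than the unhindered phenol of 11, which is kept in slight excess while 10 is added slowly.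

Step 7
Reactants: 12 2-[3,5-dimethoxy-4-(3,4,5-trimethoxyphenoxy)phenoxy]-3,4,5-trimethoxyphenol; 5 4-diazo-3,5-dimethoxycyclohexa-2,5-dien-1-one
Product: 13 4-{2-[3,5-dimethoxy-4-(3,4,5-trimethoxyphenoxy)phenoxy]-3,4,5-trimethoxyphenoxy}-3,5-dimethoxyphenol (rings D-E-F-G)
Conditions: 12 (2 equiv), Rh2(OAc)4 (2 mol %), 4 Å MS, ClCH2CH2Cl, 50 °C, Ar, dark; 5 (1 equiv) added over 8 h
Reagents that add atoms: none
Why: Proposed new method: the carbenoid O–H insertion of step 5 (same mechanism; closest known types as given there) applied to the ortho-aryloxy phenol of ring E; because the phenol unmasked on ring D is less hindered than that of 12, 12 is taken in twofold excess with 5 as the limiting reagent, and the surplus 12 is recovered.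

Step 8
Reactants: 13 tetramer phenol D-E-F-G; 10 6-diazo-3,4,5-trimethoxycyclohexa-2,4-dien-1-one
Product: 14 2-(4-{2-[3,5-dimethoxy-4-(3,4,5-trimethoxyphenoxy)phenoxy]-3,4,5-trimethoxyphenoxy}-3,5-dimethoxyphenoxy)-3,4,5-trimethoxyphenol (rings C-D-E-F-G)
Conditions: 13 (1.3 equiv), Rh2(OAc)4 (2 mol %), 4 Å MS, ClCH2CH2Cl, 50 °C, Ar, dark; 10 (1 equiv) added over 6 h
Reagents that add atoms: none
Why: Proposed new method: the ortho-quinone diazide O–H insertion of step 6 (same mechanism and closest known reaction types) on the unhindered phenol of ring D; it makes the C6–O bond of ring C and unmasks the ring C phenol, which is ortho to the new aryloxy group and so reacts more slowly than 13.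

Step 9
Reactants: 14 pentamer phenol C-D-E-F-G; 5 4-diazo-3,5-dimethoxycyclohexa-2,5-dien-1-one
Product: 15 4-[2-(4-{2-[3,5-dimethoxy-4-(3,4,5-trimethoxyphenoxy)phenoxy]-3,4,5-trimethoxyphenoxy}-3,5-dimethoxyphenoxy)-3,4,5-trimethoxyphenoxy]-3,5-dimethoxyphenol (rings B-C-D-E-F-G)
Conditions: 14 (2 equiv), Rh2(OAc)4 (2 mol %), 4 Å MS, ClCH2CH2Cl, 50 °C, Ar, dark; 5 (1 equiv) added over 8 h
Reagents that add atoms: none
Why: Proposed new method: the para-quinone diazide O–H insertion of step 5 (same mechanism and closest known reaction types) on the ortho-aryloxy phenol of ring C, run as in step 7 with 14 in recoverable excess because the phenol unmasked on ring B is the less hindered one.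

Step 10
Reactants: 15 hexamer phenol B-C-D-E-F-G; 5 4-diazo-3,5-dimethoxycyclohexa-2,5-dien-1-one
Product: 16 4-{4-[2-(4-{2-[3,5-dimethoxy-4-(3,4,5-trimethoxyphenoxy)phenoxy]-3,4,5-trimethoxyphenoxy}-3,5-dimethoxyphenoxy)-3,4,5-trimethoxyphenoxy]-3,5-dimethoxyphenoxy}-3,5-dimethoxyphenol (heptamer phenol A-B-C-D-E-F-G)
Conditions: 15 (2 equiv), Rh2(OAc)4 (2 mol %), 4 Å MS, ClCH2CH2Cl, 50 °C, Ar, dark; 5 (1 equiv) added over 8 h
Reagents that add atoms: none
Why: Proposed new method: the para-quinone diazide O–H insertion of step 5 (same mechanism and closest known reaction types) on the unhindered phenol of ring B; the ring A phenol that appears is of the same kind as that of 15, so 15 is used in recoverable excess with 5 as the limiting reagent, and the free OH of ring A needs no protection because only demethylation follows.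

Step 11
Reactants: 16 heptamer phenol A-B-C-D-E-F-G
Product: 17 CNP0292517.0 (target)
Conditions: BBr3 (40 equiv), CH2Cl2, −78 °C → rt, Ar; H2O, 0 °C; EtOAc extraction; Sephadex LH-20 (degassed MeOH)
Reagents that add atoms: none
Why: Lewis-acid cleavage of aryl methyl ethers: bromide removes the methyl group of each boron-bound OMe, the diaryl ether oxygens carry no sp3 carbon and stay intact, and hydrolysis of the boron aryloxides should free all eighteen phenols without creating a stereocentre.

**Compound list**

1 | 1,3-dimethoxy-2-nitrobenzene | COc1cccc(OC)c1[N+](=O)[O-] | starting material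
2 | N-(2,6-dimethoxyphenyl)hydroxylamine | COc1cccc(OC)c1NO | intermediate
3 | 4-amino-3,5-dimethoxyphenol | COc1cc(O)cc(OC)c1N | intermediate
4 | 4-hydroxy-2,6-dimethoxybenzenediazonium chloride | COc1cc(O)cc(OC)c1[N+]#N.[Cl-] | intermediate
5 | 4-diazo-3,5-dimethoxycyclohexa-2,5-dien-1-one (para-quinone diazide; monomer for rings F, D, B, A) | COC1=CC(=O)C=C(OC)C1=[N+]=[N-] | intermediate
6 | 3,4,5-trimethoxyphenol (ring G) | COc1cc(O)cc(OC)c1OC | starting material
7 | sodium 4-[(E)-(2-hydroxy-4,5,6-trimethoxyphenyl)diazenyl]benzenesulfonate | COc1cc(O)c(/N=N/c2ccc(cc2)S(=O)(=O)[O-])c(OC)c1OC.[Na+] | intermediate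
8 | 2-amino-3,4,5-trimethoxyphenol | Nc1c(O)cc(OC)c(OC)c1OC | intermediate
9 | 2-hydroxy-4,5,6-trimethoxybenzenediazonium chloride | Oc1cc(OC)c(OC)c(OC)c1[N+]#N.[Cl-] | intermediate
10 | 6-diazo-3,4,5-trimethoxycyclohexa-2,4-dien-1-one (ortho-quinone diazide; monomer for rings E, C) | O=C1C=C(OC)C(OC)=C(OC)C1=[N+]=[N-] | intermediate
11 | 3,5-dimethoxy-4-(3,4,5-trimethoxyphenoxy)phenol (rings F-G) | COc1cc(O)cc(OC)c1Oc1cc(OC)c(OC)c(OC)c1 | intermediate
12 | 2-[3,5-dimethoxy-4-(3,4,5-trimethoxyphenoxy)phenoxy]-3,4,5-trimethoxyphenol (rings E-F-G) | Oc1cc(OC)c(OC)c(OC)c1Oc1cc(OC)c(Oc2cc(OC)c(OC)c(OC)c2)c(OC)c1 | intermediate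
13 | 4-{2-[3,5-dimethoxy-4-(3,4,5-trimethoxyphenoxy)phenoxy]-3,4,5-trimethoxyphenoxy}-3,5-dimethoxyphenol (rings D-E-F-G) | COc1cc(O)cc(OC)c1Oc1cc(OC)c(OC)c(OC)c1Oc1cc(OC)c(Oc2cc(OC)c(OC)c(OC)c2)c(OC)c1 | intermediate
14 | 2-(4-{2-[3,5-dimethoxy-4-(3,4,5-trimethoxyphenoxy)phenoxy]-3,4,5-trimethoxyphenoxy}-3,5-dimethoxyphenoxy)-3,4,5-trimethoxyphenol (rings C-D-E-F-G) | Oc1cc(OC)c(OC)c(OC)c1Oc1cc(OC)c(Oc2cc(OC)c(OC)c(OC)c2Oc2cc(OC)c(Oc3cc(OC)c(OC)c(OC)c3)c(OC)c2)c(OC)c1 | intermediate
15 | 4-[2-(4-{2-[3,5-dimethoxy-4-(3,4,5-trimethoxyphenoxy)phenoxy]-3,4,5-trimethoxyphenoxy}-3,5-dimethoxyphenoxy)-3,4,5-trimethoxyphenoxy]-3,5-dimethoxyphenol (rings B-C-D-E-F-G) | COc1cc(O)cc(OC)c1Oc1cc(OC)c(OC)c(OC)c1Oc1cc(OC)c(Oc2cc(OC)c(OC)c(OC)c2Oc2cc(OC)c(Oc3cc(OC)c(OC)c(OC)c3)c(OC)c2)c(OC)c1 | intermediate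
16 | 4-{4-[2-(4-{2-[3,5-dimethoxy-4-(3,4,5-trimethoxyphenoxy)phenoxy]-3,4,5-trimethoxyphenoxy}-3,5-dimethoxyphenoxy)-3,4,5-trimethoxyphenoxy]-3,5-dimethoxyphenoxy}-3,5-dimethoxyphenol (rings A to G; seventeen OMe groups, one OH on ring A) | COc1cc(O)cc(OC)c1Oc1cc(OC)c(Oc2cc(OC)c(OC)c(OC)c2Oc2cc(OC)c(Oc3cc(OC)c(OC)c(OC)c3Oc3cc(OC)c(Oc4cc(OC)c(OC)c(OC)c4)c(OC)c3)c(OC)c2)c(OC)c1 | intermediate
17 | CNP0292517.0, heptameric all-ether phlorotannin (A 2,4,6-trihydroxyphenyl; B, D, F 2,6-dihydroxy-1,4-phenylene; C, E 3,4,5-trihydroxy-1,2-phenylene; G 3,4,5-trihydroxyphenyl), achiral | Oc1cc(O)c(Oc2cc(O)c(Oc3cc(O)c(O)c(O)c3Oc3cc(O)c(Oc4cc(O)c(O)c(O)c4Oc4cc(O)c(Oc5cc(O)c(O)c(O)c5)c(O)c4)c(O)c3)c(O)c2)c(O)c1 | target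

**Step count and risks**

Total step count: 11. Longest linear sequence: 9 steps (1, 2, 5, 6, 7, 8, 9, 10, 11).

The three steps most likely to fail are steps 6, 7 and 5; all three bear the label, and their fallbacks use known chemistry.

Step 6. Loss of N2 from the ortho-quinone diazide with ring contraction (Wolff rearrangement), or dimerisation of the carbenoid, may outrun O–H insertion at a carbenoid carbon crowded by C=O and C–OMe. The fallback sets out from 11 and returns at 12. An Ullmann-type coupling of the unhindered phenol 11 with 2-bromo-3,4,5-trimethoxybenzaldehyde (CuI, N,N-dimethylglycine, Cs2CO3, dioxane, 90 °C; the ortho-formyl group activates the bromide) should give 2-[3,5-dimethoxy-4-(3,4,5-trimethoxyphenoxy)phenoxy]-3,4,5-trimethoxybenzaldehyde F1. Baeyer–Villiger oxidation (mCPBA, CH2Cl2, 0 °C) should give 2-[3,5-dimethoxy-4-(3,4,5-trimethoxyphenoxy)phenoxy]-3,4,5-trimethoxyphenyl formate F2, and K2CO3 in MeOH should give 12. The formyl group thus stands in for the masked phenol of the diazide.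

Step 7. The chain may overgrow: the phenol unmasked on ring D is less hindered than the ortho-aryloxy phenol of 12 and may take up a second carbenoid faster than 12 takes up the first. Steps 9 and 10 carry the same risk. The fallback sets out from 12 and returns at 13. Nucleophilic aromatic substitution of 4-fluoro-3,5-dimethoxybenzaldehyde by the phenoxide of 12 (Cs2CO3, DMSO, 120 °C) should give 4-{2-[3,5-dimethoxy-4-(3,4,5-trimethoxyphenoxy)phenoxy]-3,4,5-trimethoxyphenoxy}-3,5-dimethoxybenzaldehyde F3, an aldehyde that cannot react a second time. Baeyer–Villiger oxidation (mCPBA, CH2Cl2, 0 °C) should give 4-{2-[3,5-dimethoxy-4-(3,4,5-trimethoxyphenoxy)phenoxy]-3,4,5-trimethoxyphenoxy}-3,5-dimethoxyphenyl formate F4, and K2CO3 in MeOH should give 13.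

Step 5. The very electron-rich phenol 6 may attack the carbenoid through its ortho carbon (C-arylation), or couple as an azo compound with the diazonium form of 5, instead of inserting through oxygen. The fallback sets out from 6 and returns at 11. Nucleophilic aromatic substitution of 4-fluoro-3,5-dimethoxybenzaldehyde by the phenoxide of 6 (K2CO3, DMSO, 120 °C) should give 3,5-dimethoxy-4-(3,4,5-trimethoxyphenoxy)benzaldehyde F5. Baeyer–Villiger oxidation (mCPBA, CH2Cl2, 0 °C) should give 3,5-dimethoxy-4-(3,4,5-trimethoxyphenoxy)phenyl formate F6, and K2CO3 in MeOH should give 11.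

Further compounds
F1 | step 6 | 2-[3,5-dimethoxy-4-(3,4,5-trimethoxyphenoxy)phenoxy]-3,4,5-trimethoxybenzaldehyde | O=Cc1cc(OC)c(OC)c(OC)c1Oc1cc(OC)c(Oc2cc(OC)c(OC)c(OC)c2)c(OC)c1
F2 | step 6 | 2-[3,5-dimethoxy-4-(3,4,5-trimethoxyphenoxy)phenoxy]-3,4,5-trimethoxyphenyl formate | O=COc1cc(OC)c(OC)c(OC)c1Oc1cc(OC)c(Oc2cc(OC)c(OC)c(OC)c2)c(OC)c1
F3 | step 7 | 4-{2-[3,5-dimethoxy-4-(3,4,5-trimethoxyphenoxy)phenoxy]-3,4,5-trimethoxyphenoxy}-3,5-dimethoxybenzaldehyde | COc1cc(C=O)cc(OC)c1Oc1cc(OC)c(OC)c(OC)c1Oc1cc(OC)c(Oc2cc(OC)c(OC)c(OC)c2)c(OC)c1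
F4 | step 7 | 4-{2-[3,5-dimethoxy-4-(3,4,5-trimethoxyphenoxy)phenoxy]-3,4,5-trimethoxyphenoxy}-3,5-dimethoxyphenyl formate | COc1cc(OC=O)cc(OC)c1Oc1cc(OC)c(OC)c(OC)c1Oc1cc(OC)c(Oc2cc(OC)c(OC)c(OC)c2)c(OC)c1
F5 | step 5 | 3,5-dimethoxy-4-(3,4,5-trimethoxyphenoxy)benzaldehyde | COc1cc(C=O)cc(OC)c1Oc1cc(OC)c(OC)c(OC)c1
F6 | step 5 | 3,5-dimethoxy-4-(3,4,5-trimethoxyphenoxy)phenyl formate | COc1cc(OC=O)cc(OC)c1Oc1cc(OC)c(OC)c(OC)c1
A1 | direct plan | 6-(4-bromo-2,6-dimethoxyphenoxy)-2,3,4-trimethoxyphenol | COc1cc(Br)cc(OC)c1Oc1cc(OC)c(OC)c(OC)c1O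
A2 | direct plan | 6-[2,6-dimethoxy-4-(2,4,6-trimethoxyphenoxy)phenoxy]-2,3,4-trimethoxyphenol | COc1cc(OC)c(Oc2cc(OC)c(Oc3cc(OC)c(OC)c(OC)c3O)c(OC)c2)c(OC)c1
A3 | direct plan | 1-(4-bromo-2,6-dimethoxyphenoxy)-2-[3,5-dimethoxy-4-(3,4,5-trimethoxyphenoxy)phenoxy]-3,4,5-trimethoxybenzene | COc1cc(Br)cc(OC)c1Oc1cc(OC)c(OC)c(OC)c1Oc1cc(OC)c(Oc2cc(OC)c(OC)c(OC)c2)c(OC)c1
A4 | direct plan | octadeca-O-methyl ether of the target | COc1cc(OC)c(Oc2cc(OC)c(Oc3cc(OC)c(OC)c(OC)c3Oc3cc(OC)c(Oc4cc(OC)c(OC)c(OC)c4Oc4cc(OC)c(Oc5cc(OC)c(OC)c(OC)c5)c(OC)c4)c(OC)c3)c(OC)c2)c(OC)c1
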